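The south run holds 1.50 times the substrate of the south-east run on the same free catalyst, and at 2.5 min its product reads 1.53 times as much.

| flask | substrate | free catalyst | time |
|---|---|---|---|
| south-east | 0.800 M | 0.0640 M |  |
| south | 1.20 M | 0.0640 M |  |
| north | 0.800 M | 0.0640 M | 92 min |

| south-east run: time / min | south-east run: [product] / M | south run: time / min | south run: [product] / M |
|---|---|---|---|
| 0.83 | 0.085 | 0.83 | 0.117 |
| 2.5 | 0.199 | 2.5 | 0.305 |
| 4.8 | 0.317 | 4.8 | 0.441 |
| 7.6 | 0.406 | 7.6 | 0.534 |
| 11 | 0.443 | 11 | 0.613 |
| 15 | 0.478 | 15 | 0.672 |
| 19 | 0.494 | 19 | 0.700 |
| 23 | 0.518 | 23 | 0.681 |

(each reading ± 0.008 M)

- how the opening rate goes with [substrate] round the charge of the south-east run: the exponent of the rate at two percent of substrate gone to product (one fixed amount of product, the same in the runs compared)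
- product in the north run at 92 min, as a share of the substrate charged

I reckon with two times. The first is a pseudo-first-order time, the one in which substrate would fall by a factor e at the opening pace. I get it by dividing 2.5 min by the logarithm of charge over substrate left.

South-east run: opening time 8.74 min
South run: 8.53 min

Opening times that nearly match across unequal charges point to a rate close to proportional to substrate, so from their ratio I read an order of 1.06.

The second is the stall time, in which that pace fades by a factor e. If the pace fades so, the logarithm of charge over substrate left climbs towards stall time over opening time, and that ratio gives the end share. In the south-east run the logarithm reads 1.04 at 23 min.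

Stall time, first pass: 9.11 min
End ratio, with the fading left after 23 min: 1.13

The north run has the south-east charge, and 92 min is 10.1 stall times, so I commit to 67.7%.

The forecast gives 0.75 and 67%, a lower order than mine, and it sets that order between the early product ratios and the plateaus: “I compromise on about 0.75.”

The flask gives an order of 1.0 and 67.1%.

    free catalyst + substrate → product + free catalyst (2.184 M⁻¹ min⁻¹)
    free catalyst → spent catalyst (0.07140 min⁻¹)
    2 substrate → homo dimer (0.04716 M⁻¹ min⁻¹)

With the south-east opening time 8.74 min and no fading, product would come to half of the charge at 6.06 min, against a simulated 8.37 min in the south-east run. In the north run, two steps together hold the product at 67.1%: free catalyst going to spent catalyst, and substrate going to homo dimer. Without the first step that run reaches 80.0%, and without the second 85.8%.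

(The earlier runs and the new flask come from a simulation from invented constants; scatter was added.)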